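**Plan**

1. Target: all-trans (2R,3R,4R)-chroman. Numbering: O1, C2, C3, C4, C4a–C8a; ring A = fused benzo ring with the C7 methoxy group; ring B = 2,4-dimethoxyphenyl on C2; ring C = pyran ring; C9 = benzylic CH2 on C3.
2. Cuts, in retrosynthetic order: C4–C(styryl); then C3–C9 together with a temporary C4–C9 bond, C9 carrying a removable carboxyl group; then C2–C1' (ring B).
3. Enabling feature: C9 is bonded to C3 and is one atom away from C4, and C4 is the benzylic carbon of ring A with O1 ortho and the C7 methoxy group para to C4a. A cyclopropane C3–C9–C4 fused to ring C is therefore a donor–acceptor cyclopropane once C9 bears an ester, and it breaks at C4–C9.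
4. Forward order: ring C comes from 7-methoxycoumarin; ring B is added at C2 of the derived chromene acetal; a rhodium carbenoid closes the three-membered ring across C3=C4; an (E)-styryl trifluoroborate opens it at C4; the ester on C9 is excised (zinc, then radical decarboxylation); the two acetates are removed last.
5. Stereochemistry: C2 from the chiral acid catalyst of the boronate addition; C3 from carbenoid attack anti to ring B; C4 from backside opening trans to the C3–C9 bond; the alkene geometry from the (E)-alkenylboron reagent.

Key step: step 7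

Remark (assumption): the sense of induction of the tartaric-acid-derived catalyst in step 3 with this ortho-substituted aryl boronate is not assigned here; the antipode that delivers (R)-6 is meant, and both antipodes derive from the commercial tartaric acids.

Remark: compounds 16, 17 and 18 are carried as mixtures of the two epimers at C9, which becomes a CH2 group in step 12.

**Route**

Step 1
Reactants: 1 7-methoxycoumarin
Product: 3 2-ethoxy-7-methoxy-2H-chromene, via lactol 2 (not isolated)
Conditions: i-Bu2AlH (1.1 equiv), toluene, −78 °C; aq. potassium sodium tartrate; then EtOH, pyridinium p-toluenesulfonate (cat.), rt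
Reagents that add atoms: ethanol, CCO
Why: Low-temperature hydride reduction of the lactone stops at the aluminium hemiacetal, and acid-catalysed acetalisation of the resulting lactol with ethanol should give the stable racemic mixed acetal, whose C2 centre is erased in step 3.

Step 2
Reactants: 4 2,4-dimethoxyphenylboronic acid
Product: 5 diethyl (2,4-dimethoxyphenyl)boronate
Conditions: EtOH (excess), toluene, 3 Å molecular sieves, 40 °C; concentrate, use crude
Reagents that add atoms: ethanol, CCO
Why: Esterification of a boronic acid with removal of water gives the exchangeable dialkyl boronate that the chiral hydroxy acid of step 3 must be able to displace.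

Step 3
Reactants: 3 2-ethoxy-7-methoxy-2H-chromene; 5 diethyl (2,4-dimethoxyphenyl)boronate
Product: 6 (2R)-2-(2,4-dimethoxyphenyl)-7-methoxy-2H-chromene
Conditions: tartaric acid mono(N,N-dibenzylamide) (antipode giving 2R, 5 mol%), Yb(OTf)3 (5 mol%), EtOAc, −20 to 4 °C
Reagents that add atoms: none
Why: Enantioselective boronate addition to a chromene acetal under combined chiral Brønsted acid and Lewis acid catalysis: the lanthanide triflate ionises the acetal to the planar 2H-chromenylium ion, the chiral hydroxy acid exchanges onto boron, and the resulting chiral boronate transfers ring B to one face of C2, so the catalyst sets C2.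

Step 4
Reactants: 7 4-hydroxyphenylacetic acid
Product: 8 2,2,2-trichloroethyl 2-(4-hydroxyphenyl)acetate
Conditions: Cl3CCH2OH (3 equiv), p-TsOH·H2O (cat.), toluene, reflux, Dean–Stark trap
Reagents that add atoms: 2,2,2-trichloroethanol, OCC(Cl)(Cl)Cl
Why: Fischer esterification with azeotropic removal of water acylates the alcohol only, because the phenol is not esterified under acid catalysis.

Step 5
Reactants: 8 2,2,2-trichloroethyl 2-(4-hydroxyphenyl)acetate
Product: 9 2,2,2-trichloroethyl 2-(4-acetoxyphenyl)acetate
Conditions: Ac2O, pyridine, CH2Cl2, 0 °C to rt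
Reagents that add atoms: acetic anhydride, CC(=O)OC(C)=O
Why: Standard O-acetylation of a phenol; the acetate is chosen because it tolerates BF3·OEt2, KHF2 and Zn/AcOH and leaves with the second acetate in the last step.

Step 6
Reactants: 9 2,2,2-trichloroethyl 2-(4-acetoxyphenyl)acetate
Product: 10 2,2,2-trichloroethyl 2-(4-acetoxyphenyl)-2-diazoacetate
Conditions: 4-acetamidobenzenesulfonyl azide (1.3 equiv), DBU (1.5 equiv), MeCN, 0 °C, short reaction time
Reagents that add atoms: 4-acetamidobenzenesulfonyl azide, CC(=O)Nc1ccc(cc1)S(=O)(=O)N=[N+]=[N-]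
Why: Regitz diazo transfer to the acidic benzylic position of an arylacetate, which is fast at 0 °C so that the aryl acetate should not suffer from the amidine base.

Step 7
Reactants: 6 (2R)-2-(2,4-dimethoxyphenyl)-7-methoxy-2H-chromene; 10 2,2,2-trichloroethyl 2-(4-acetoxyphenyl)-2-diazoacetate
Product: 11 2,2,2-trichloroethyl (1S,1aS,2R,7bS)-1-(4-acetoxyphenyl)-2-(2,4-dimethoxyphenyl)-5-methoxy-1,1a,2,7b-tetrahydrocyclopropa[c]chromene-1-carboxylate (cyclopropane on the face of ring C opposite ring B; acetoxyphenyl endo, ester exo)
Conditions: Rh2(OAc)4 (1 mol%), CH2Cl2, 4 Å molecular sieves, rt, 10 (1.5 equiv) added over 3 h; chromatography on Et3N-deactivated silica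
Reagents that add atoms: none
Why: Rh2(OAc)4 releases N2 from 10 and the donor/acceptor rhodium carbenoid adds to the C3=C4 bond of 6 in one concerted but asynchronous step, the bond to C3 leading while positive charge builds at C4 next to the methoxy-substituted ring A. The closest known reaction type is the dirhodium-carboxylate-catalysed cyclopropanation of styrenes and cyclic cis-styrenes (indene, 1,2-dihydronaphthalene, 2H-chromenes) with aryldiazoacetates. The three-membered ring C3–C9–C4 closes by this [2+1] addition of the carbene carbon to one face of the alkene, which makes the fusion to ring C cis and forms C3–C9 and C4–C9 together. C3 and C4 are both fixed by the face of attack, which should be the one opposite ring B on the neighbouring C2 stereocentre (substrate control), and C9 by the usual preference of such carbenoids to turn the ester away from the alkene substituents (aryl endo), a centre that is erased later. The step needs face selectivity and chemoselectivity for the alkene over insertion into the activated C2–H bond or attack on the dimethoxyarene; ring B shields one face of the adjacent alkene carbon, the C2–H bond is tertiary and hindered, and the electron-rich cis-styrene is the most nucleophilic π-bond present. Slow addition of 10 keeps carbene dimerisation down, and the trichloroethyl ester is chosen because zinc can remove it later without base.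

Step 8
Reactants: 12 4-acetoxystyrene; 13 vinylboronic acid pinacol ester
Product: 14 4-[(E)-2-(4,4,5,5-tetramethyl-1,3,2-dioxaborolan-2-yl)ethenyl]phenyl acetate
Conditions: second-generation Grubbs catalyst RuCl2(=CHPh)(PCy3)(H2IMes) (3 mol%), CH2Cl2, 40 °C
Reagents that add atoms: none
Why: Olefin cross-metathesis of a styrene with the vinyl boronate, driven by loss of ethene, should give the thermodynamically preferred (E)-alkenyl boronate.

Step 9
Reactants: 14 4-[(E)-2-(4,4,5,5-tetramethyl-1,3,2-dioxaborolan-2-yl)ethenyl]phenyl acetate
Product: 15 potassium (E)-[2-(4-acetoxyphenyl)ethenyl]trifluoroborate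
Conditions: KHF2 (4 equiv, aq.), MeOH, rt; crystallisation from acetone/Et2O
Reagents that add atoms: potassium hydrogen difluoride, F.[F-].[K+]
Why: Standard conversion of a pinacol boronate into the crystalline trifluoroborate salt with retention of alkene geometry; the weakly acidic medium leaves the aryl acetate intact.

Step 10
Reactants: 11 cyclopropa[c]chromene ester; 15 potassium (E)-[2-(4-acetoxyphenyl)ethenyl]trifluoroborate
Product: 16 2,2,2-trichloroethyl 2-(4-acetoxyphenyl)-2-[(2R,3S,4R)-4-[(E)-2-(4-acetoxyphenyl)ethenyl]-2-(2,4-dimethoxyphenyl)-7-methoxychroman-3-yl]acetate (both epimers at C9)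
Conditions: 15 (2 equiv), BF3·OEt2 (2 equiv), CH2Cl2/MeCN, −40 to 0 °C; then H2O
Reagents that add atoms: none
Why: Proposed new method: BF3 bound to the ester carbonyl polarises the C4–C9 bond, which already leans towards heterolysis because C4 is a benzylic carbon of ring A with O1 ortho and the C7 methoxy group para, and the alkenyltrifluoroborate attacks C4 through its boron-bearing carbon on the face opposite the departing C9 (SN2-like inversion; an ion-paired benzylic cation would be attacked on the same face, anti to the C3 substituent), after which loss of the boron group restores the E alkene and the boron enolate is protonated at C9 on work-up; the closest known reaction types are the Lewis-acid-promoted opening of 2-arylcyclopropane-1,1-diesters by alkenyl- and aryltrifluoroborates and the BF3-mediated alkenylation of benzylic cations by the same reagents, whereas a cyclopropane with a single ester and an aryl group on the acceptor carbon has not been opened in this way.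

Step 11
Reactants: 16 trichloroethyl ester (both epimers at C9)
Product: 17 2-(4-acetoxyphenyl)-2-[(2R,3S,4R)-4-[(E)-2-(4-acetoxyphenyl)ethenyl]-2-(2,4-dimethoxyphenyl)-7-methoxychroman-3-yl]acetic acid (both epimers at C9)
Conditions: Zn dust (10 equiv), AcOH/THF, rt
Reagents that add atoms: none
Why: Reductive cleavage of a 2,2,2-trichloroethyl ester: zinc reduces a C–Cl bond and β-elimination releases the carboxylate and 1,1-dichloroethene, independent of the steric crowding at C9 and without touching the aryl acetates, the styrene or the benzylic ether.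

Step 12
Reactants: 17 carboxylic acid (both epimers at C9)
Product: 19 (2R,3R,4R)-3-(4-acetoxybenzyl)-4-[(E)-2-(4-acetoxyphenyl)ethenyl]-2-(2,4-dimethoxyphenyl)-7-methoxychroman, via N-acyloxyphthalimide 18 (not isolated)
Conditions: N-hydroxyphthalimide, DIC, CH2Cl2, rt; filter, concentrate; then [Ru(bpy)3]Cl2 (1 mol%), Hantzsch ester (1.5 equiv), i-Pr2NEt, degassed CH2Cl2, blue LEDs, rt
Reagents that add atoms: none
Why: Carbodiimide coupling gives the redox-active ester, and its single-electron reduction by the photoreduced ruthenium complex releases phthalimide anion, CO2 and the benzylic C9 radical, which takes a hydrogen atom from the Hantzsch ester (reductive radical decarboxylation); the reductive manifold spares the electron-rich arenes and the styrene, the low triplet energy of the sensitiser should not isomerise the E alkene, and both C9 epimers converge on one CH2 group.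

Step 13
Reactants: 19 diacetate of the target
Product: 20 caraganin C, (2R,3R,4R)-2-(2,4-dimethoxyphenyl)-3-(4-hydroxybenzyl)-4-[(E)-2-(4-hydroxyphenyl)ethenyl]-7-methoxychroman
Conditions: K2CO3 (0.5 equiv), degassed MeOH, rt; aq. NH4Cl
Reagents that add atoms: none
Why: Base-catalysed transesterification (Zemplén-type methanolysis) removes both aryl acetates, and no stereocentre of the chroman is acidic enough to epimerise under carbonate.

**Compound list**

1 | 7-methoxycoumarin | COc1ccc2C=CC(=O)Oc2c1 | starting material
2 | 7-methoxy-2H-chromen-2-ol (lactol, racemic) | COc1ccc2C=CC(O)Oc2c1 | intermediate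
3 | 2-ethoxy-7-methoxy-2H-chromene (racemic) | CCOC1C=Cc2ccc(OC)cc2O1 | intermediate
4 | 2,4-dimethoxyphenylboronic acid | COc1ccc(B(O)O)c(OC)c1 | starting material
5 | diethyl (2,4-dimethoxyphenyl)boronate | CCOB(OCC)c1ccc(OC)cc1OC | intermediate
6 | (2R)-2-(2,4-dimethoxyphenyl)-7-methoxy-2H-chromene | COc1ccc2c(c1)O[C@@H](c1ccc(OC)cc1OC)C=C2 | intermediate
7 | 4-hydroxyphenylacetic acid | OC(=O)Cc1ccc(O)cc1 | starting material
8 | 2,2,2-trichloroethyl 2-(4-hydroxyphenyl)acetate | Oc1ccc(CC(=O)OCC(Cl)(Cl)Cl)cc1 | intermediate
9 | 2,2,2-trichloroethyl 2-(4-acetoxyphenyl)acetate | CC(=O)Oc1ccc(CC(=O)OCC(Cl)(Cl)Cl)cc1 | intermediate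
10 | 2,2,2-trichloroethyl 2-(4-acetoxyphenyl)-2-diazoacetate | CC(=O)Oc1ccc(cc1)C(=[N+]=[N-])C(=O)OCC(Cl)(Cl)Cl | intermediate
11 | 2,2,2-trichloroethyl (1S,1aS,2R,7bS)-1-(4-acetoxyphenyl)-2-(2,4-dimethoxyphenyl)-5-methoxy-1,1a,2,7b-tetrahydrocyclopropa[c]chromene-1-carboxylate (cyclopropane anti to ring B, acetoxyphenyl endo) | COc1ccc2c(c1)O[C@@H](c1ccc(OC)cc1OC)[C@@H]3[C@@](c1ccc(OC(C)=O)cc1)(C(=O)OCC(Cl)(Cl)Cl)[C@H]23 | intermediate
12 | 4-acetoxystyrene | CC(=O)Oc1ccc(C=C)cc1 | starting material
13 | vinylboronic acid pinacol ester | C=CB1OC(C)(C)C(C)(C)O1 | starting material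
14 | 4-[(E)-2-(4,4,5,5-tetramethyl-1,3,2-dioxaborolan-2-yl)ethenyl]phenyl acetate | CC(=O)Oc1ccc(/C=C/B2OC(C)(C)C(C)(C)O2)cc1 | intermediate
15 | potassium (E)-[2-(4-acetoxyphenyl)ethenyl]trifluoroborate | CC(=O)Oc1ccc(/C=C/[B-](F)(F)F)cc1.[K+] | intermediate
16 | 2,2,2-trichloroethyl 2-(4-acetoxyphenyl)-2-[(2R,3S,4R)-4-[(E)-2-(4-acetoxyphenyl)ethenyl]-2-(2,4-dimethoxyphenyl)-7-methoxychroman-3-yl]acetate (both epimers at C9) | COc1ccc2c(c1)O[C@@H](c1ccc(OC)cc1OC)[C@H](C(C(=O)OCC(Cl)(Cl)Cl)c1ccc(OC(C)=O)cc1)[C@H]2/C=C/c1ccc(OC(C)=O)cc1 | intermediate
17 | 2-(4-acetoxyphenyl)-2-[(2R,3S,4R)-4-[(E)-2-(4-acetoxyphenyl)ethenyl]-2-(2,4-dimethoxyphenyl)-7-methoxychroman-3-yl]acetic acid (both epimers at C9) | COc1ccc2c(c1)O[C@@H](c1ccc(OC)cc1OC)[C@H](C(C(=O)O)c1ccc(OC(C)=O)cc1)[C@H]2/C=C/c1ccc(OC(C)=O)cc1 | intermediate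
18 | 1,3-dioxoisoindolin-2-yl ester of 17 (N-acyloxyphthalimide, both epimers at C9) | COc1ccc2c(c1)O[C@@H](c1ccc(OC)cc1OC)[C@H](C(C(=O)ON1C(=O)c3ccccc3C1=O)c1ccc(OC(C)=O)cc1)[C@H]2/C=C/c1ccc(OC(C)=O)cc1 | intermediate
19 | (2R,3R,4R)-3-(4-acetoxybenzyl)-4-[(E)-2-(4-acetoxyphenyl)ethenyl]-2-(2,4-dimethoxyphenyl)-7-methoxychroman | COc1ccc2c(c1)O[C@@H](c1ccc(OC)cc1OC)[C@H](Cc1ccc(OC(C)=O)cc1)[C@H]2/C=C/c1ccc(OC(C)=O)cc1 | intermediate
20 | caraganin C, (2R,3R,4R)-2-(2,4-dimethoxyphenyl)-3-(4-hydroxybenzyl)-4-[(E)-2-(4-hydroxyphenyl)ethenyl]-7-methoxychroman (2,3-trans, 3,4-trans) | COc1ccc2c(c1)O[C@@H](c1ccc(OC)cc1OC)[C@H](Cc1ccc(O)cc1)[C@H]2/C=C/c1ccc(O)cc1 | target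

**Count and risks**

Total step count: 13 (three branches, joined in steps 7 and 10).
Longest linear sequence: 8 steps (steps 4, 5, 6, 7, 10, 11, 12, 13, from 4-hydroxyphenylacetic acid 7).

Steps most likely to fail:

1. Step 10 (proposed new method). Three processes may intervene:
   - the opened C4 cation may lose the C3 proton, giving elimination instead of substitution;
   - the alkenyl group may be delivered from boron held on the ester, on the same face as C9, giving retention at C4;
   - the reagent may be protodeboronated before it reacts.

   The fallback uses known chemistry, sets out from 11 and returns at 16. Acid-catalysed methanolysis of the cyclopropane (TfOH cat., MeOH/CH2Cl2, 0 °C), a known solvolytic opening of donor–acceptor cyclopropanes by alcohols, should give the 4-methoxychroman ester F1. Ionisation of this benzylic ether with BF3·OEt2 in the presence of 15 (CH2Cl2/MeCN, −40 °C), a known substitution of electron-rich secondary benzylic ethers by alkenyltrifluoroborates, should then give 16. In this variant C4 is set by attack anti to the C3 substituent on the free cation and no longer by inversion.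

2. Step 7. The carbenoid may insert into the C2–H bond or attack an arene, the face selectivity may be poor, or the very electron-rich cyclopropane may ionise on the Lewis-acidic catalyst or on silica and then lose a proton.

   The fallback gives up the cyclopropane, sets out from 6 and 9 and returns at 16. Wohl–Ziegler bromination of 9 (NBS, AIBN, PhCF3, 80 °C) should give the α-bromo ester F2. A photoredox radical–polar crossover alkoxyalkylation of 6 with this bromide (fac-Ir(ppy)3 cat., MeOH, 2,6-lutidine, MeCN, blue LEDs) adds the benzylic ester radical to C3 anti to ring B, oxidises the C4 radical to the cation and traps it with methanol. This should give the 4-methoxychroman ester F1, possibly as a mixture at C4, which is of no consequence. BF3·OEt2-mediated substitution of its methoxy group by 15, as in the first fallback, should then lead to 16.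

3. Step 3. Aryl transfer from the ortho-substituted boronate may be slow, enantioface discrimination may be poor, or the electron-rich boronate may be protodeboronated.

   The fallback sets out from 4 and returns at 6. Enantioselective conjugate addition of 4 to purchased 7-methoxychromone F3 (Pd(OCOCF3)2, the pyridine–oxazoline ligand t-BuPyOx in the antipode giving 2R, NH4PF6, H2O, ClCH2CH2Cl, 60 °C) should give the (2R)-flavanone F4. Reduction with NaBH4 in MeOH should give the flavan-4-ol F5, and dehydration under neutral conditions (Burgess reagent, THF, 50 °C) should give 6 without exposing C2 to acid.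

**Further compounds**

F1 | step 10 | 2,2,2-trichloroethyl 2-(4-acetoxyphenyl)-2-[(2R,3R,4R)-2-(2,4-dimethoxyphenyl)-4,7-dimethoxychroman-3-yl]acetate (2,3-trans, 3,4-trans; both epimers at C9) | COc1ccc2c(c1)O[C@@H](c1ccc(OC)cc1OC)[C@H](C(C(=O)OCC(Cl)(Cl)Cl)c1ccc(OC(C)=O)cc1)[C@H]2OC
F2 | step 7 | 2,2,2-trichloroethyl 2-(4-acetoxyphenyl)-2-bromoacetate (racemic) | CC(=O)Oc1ccc(cc1)C(Br)C(=O)OCC(Cl)(Cl)Cl
F3 | step 3 | 7-methoxy-4H-chromen-4-one (commercial starting material of the fallback) | COc1ccc2C(=O)C=COc2c1
F4 | step 3 | (2R)-2-(2,4-dimethoxyphenyl)-7-methoxychroman-4-one | COc1ccc2c(c1)O[C@@H](c1ccc(OC)cc1OC)CC2=O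
F5 | step 3 | (2R,4R)-2-(2,4-dimethoxyphenyl)-7-methoxychroman-4-ol (2,4-cis) | COc1ccc2c(c1)O[C@@H](c1ccc(OC)cc1OC)C[C@H]2O
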